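## Retrosynthetic overview

1. Labels follow the hydrindene numbering of the target: cyclopentene C1(Et)=C2–C3(H)(Me)–C3a–C7a and cyclohexene C3a–C4(Me)=C5–C6(Me)(dienyl)–C7(Me)(CO2H)–C7a. The key disconnection cuts C3a–C7a and C6–C7 in one intramolecular Diels–Alder reaction of the acyclic (2E,4Z)-dienal 14. Both rings and the four stereocentres C3a, C6, C7 and C7a (with the vicinal quaternary pair C6/C7) form together, relayed from the one purchased stereocentre C3.
2. The feature used: the C4=C5 alkene flanked by C3a and C6 is the retron of the diene C3a=C4–C5=C6 (first diene of an all-E styryl tetraene). C7/C7a is an (E)-2-methylenal dienophile, and the C1=C2 alkene is the Z-alkene of the three-atom tether C3–C2=C1.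
3. The dienal is released in the flask by MnO2 oxidation of hexaenol 13; CHO → CO2H (Pinnick) is the last step.
4. 13 comes from Negishi coupling (C1–C7a bond) of Z-iodoalkene 10 with the alkenylalane from propargyl alcohol. 10 comes from methyl (S)-3-hydroxy-2-methylpropanoate by Z-selective iodo-olefination (C1=C2), three Wittig homologations and a benzyl HWE.
5. Ring order: no ring before step 11; cyclopentene and cyclohexene close simultaneously.

Key step: step 11

Remark: both enantiomers of methyl 3-hydroxy-2-methylpropanoate are commercial; the (S)-ester supplies C3. Where a name and a SMILES string differ, the SMILES string is meant.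

## Route

Step 1
Reactants: 1 methyl (S)-3-hydroxy-2-methylpropanoate
Product: 2 methyl (S)-3-[(tert-butyldimethylsilyl)oxy]-2-methylpropanoate
Conditions: TBSCl, imidazole, CH2Cl2, 0 °C to rt
Reagents that add atoms: tert-butyldimethylsilyl chloride, CC(C)(C)[Si](C)(C)Cl
Why: Imidazole-mediated silylation masks the primary alcohol for the olefination at the other terminus and does not touch the stereocentre.

Step 2
Reactants: 2 methyl (S)-3-[(tert-butyldimethylsilyl)oxy]-2-methylpropanoate
Product: 3 (S)-3-[(tert-butyldimethylsilyl)oxy]-2-methylpropanal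
Conditions: DIBAL-H (1.1 equiv), CH2Cl2, −78 °C; aq. potassium sodium tartrate
Reagents that add atoms: none
Why: Partial DIBAL-H reduction of the ester at −78 °C stops at the aluminium hemiacetal and should give the α-methyl aldehyde without epimerisation when it is used crude and cold.

Step 3
Reactants: 3 (S)-3-[(tert-butyldimethylsilyl)oxy]-2-methylpropanal
Product: 4 tert-butyl{[(2R,3Z)-4-iodo-2-methylhex-3-en-1-yl]oxy}dimethylsilane
Conditions: n-PrPPh3Br, n-BuLi, THF, 0 °C to rt; I2, −78 °C; NaHMDS, −78 to −20 °C; then 3, −78 to −20 °C, dark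
Reagents that add atoms: propyltriphenylphosphonium bromide, CCC[P+](c1ccccc1)(c1ccccc1)c1ccccc1.[Br-]; iodine, II
Why: Stork–Zhao-type Wittig olefination with the α-iodo ylide made in situ should place iodine cis to the chain (Z), which fixes the later C1=C2 geometry (ethyl trans to C3) and leaves the coupling handle on C1.

Step 4
Reactants: 4 tert-butyl{[(2R,3Z)-4-iodo-2-methylhex-3-en-1-yl]oxy}dimethylsilane
Product: 5 (2R,3Z)-4-iodo-2-methylhex-3-en-1-ol
Conditions: CSA (10 mol %), MeOH/CH2Cl2, 0 °C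
Reagents that add atoms: none
Why: Acid-catalysed methanolysis removes the primary TBS ether, and the iodoalkene and the stereocentre are inert to it.

Step 5
Reactants: 5 (2R,3Z)-4-iodo-2-methylhex-3-en-1-ol
Product: 6 (2R,3Z)-4-iodo-2-methylhex-3-enal
Conditions: Dess–Martin periodinane, pyridine, CH2Cl2, 0 °C; used at once
Reagents that add atoms: none
Why: Dess–Martin oxidation under buffered, non-basic conditions should give the β,γ-unsaturated α-methyl aldehyde without enolisation or alkene migration.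

Step 6
Reactants: 6 (2R,3Z)-4-iodo-2-methylhex-3-enal
Product: 7 (2E,4S,5Z)-6-iodo-2,4-dimethylocta-2,5-dienal
Conditions: Ph3P=C(Me)CHO (1.5 equiv), PhMe, 70 °C, dark
Reagents that add atoms: 2-(triphenylphosphoranylidene)propanal, CC(C=O)=P(c1ccccc1)(c1ccccc1)c1ccccc1
Why: The Wittig reaction with the stabilised formyl ylide is E-selective and needs no added base, so the α-stereocentre of 6 should survive while the C3a=C4(Me) alkene is formed.

Step 7
Reactants: 7 (2E,4S,5Z)-6-iodo-2,4-dimethylocta-2,5-dienal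
Product: 8 (2E,4E,6S,7Z)-8-iodo-2,4,6-trimethyldeca-2,4,7-trienal
Conditions: Ph3P=C(Me)CHO (2 equiv), PhMe, 100 °C, dark
Reagents that add atoms: 2-(triphenylphosphoranylidene)propanal, CC(C=O)=P(c1ccccc1)(c1ccccc1)c1ccccc1
Why: A second E-selective Wittig homologation with the same stabilised ylide adds the C5=C6(Me) unit; the dienal product is less electrophilic than 7, which limits over-homologation.

Step 8
Reactants: 8 (2E,4E,6S,7Z)-8-iodo-2,4,6-trimethyldeca-2,4,7-trienal
Product: 9 (2E,4E,6E,8S,9Z)-10-iodo-2,4,6,8-tetramethyldodeca-2,4,6,9-tetraenal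
Conditions: Ph3P=C(Me)CHO (3 equiv), PhMe, 110 °C, dark
Reagents that add atoms: 2-(triphenylphosphoranylidene)propanal, CC(C=O)=P(c1ccccc1)(c1ccccc1)c1ccccc1
Why: A third E-selective Wittig homologation installs the methyl-bearing alkene of the side chain under neutral conditions.

Step 9
Reactants: 9 (2E,4E,6E,8S,9Z)-10-iodo-2,4,6,8-tetramethyldodeca-2,4,6,9-tetraenal
Product: 10 [(1E,3E,5E,7E,9S,10Z)-11-iodo-3,5,7,9-tetramethyltrideca-1,3,5,7,10-pentaen-1-yl]benzene
Conditions: (EtO)2P(O)CH2Ph, LiHMDS, THF, −78 °C; then 9, −78 to 0 °C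
Reagents that add atoms: diethyl benzylphosphonate, CCOP(=O)(Cc1ccccc1)OCC
Why: Horner–Wadsworth–Emmons olefination with the pre-formed benzylphosphonate anion gives the E-styryl terminus, and cold addition to the aldehyde should outrun deprotonation of the doubly allylic C–H.

Step 10
Reactants: 10 [(1E,3E,5E,7E,9S,10Z)-11-iodo-3,5,7,9-tetramethyltrideca-1,3,5,7,10-pentaen-1-yl]benzene; 11 prop-2-yn-1-ol
Product: 13 (2E,4Z,6S,7E,9E,11E,13E)-4-ethyl-2,6,8,10,12-pentamethyl-14-phenyltetradeca-2,4,7,9,11,13-hexaen-1-ol, via (E)-[3-(dimethylalumanyloxy)-2-methylprop-1-en-1-yl]dimethylalumane 12 (not isolated)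
Conditions: 11, Me3Al (3 equiv), Cp2ZrCl2 (0.3 equiv), (CH2Cl)2, 0 °C to rt; then 10, Pd(PPh3)4 (5 mol %), ZnCl2 (co-catalyst), THF, rt; aq. potassium sodium tartrate
Reagents that add atoms: trimethylaluminium, C[Al](C)C
Why: Zr-catalysed syn-methylalumination of the alkyne gives the (E)-alkenylalane regioselectively, and Pd/Zn-cocatalysed Negishi coupling with the iodoalkene retains the geometry of both partners, which should give the (2E,4Z)-dienol.

Step 11
Reactants: 13 (2E,4Z,6S,7E,9E,11E,13E)-4-ethyl-2,6,8,10,12-pentamethyl-14-phenyltetradeca-2,4,7,9,11,13-hexaen-1-ol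
Product: 15 (1R,3aR,4R,5S,7aS)-3-ethyl-1,4,5,7-tetramethyl-5-[(1E,3E)-2-methyl-4-phenylbuta-1,3-dien-1-yl]-3a,4,5,7a-tetrahydro-1H-indene-4-carbaldehyde, via (2E,4Z,6S,7E,9E,11E,13E)-4-ethyl-2,6,8,10,12-pentamethyl-14-phenyltetradeca-2,4,7,9,11,13-hexaenal 14 (not isolated)
Conditions: activated MnO2 (20 equiv), CH2Cl2, rt, dark; filter; PhMe, BHT (cat.), 60 °C
Reagents that add atoms: none
Why: MnO2 oxidises the allylic alcohol to dienal 14, whose enal alkene C7=C7a then adds to the proximal diene C3a=C4–C5=C6 in a concerted type-1 intramolecular Diels–Alder reaction; the closest known reaction type is the thermal, oxidation-triggered cyclisation of terminally activated 1,3,8-nonatrienes to trans-hydrindenes. The cyclopentene closes through the internal bond C3a–C7a across the tether C3–C2=C1, whose Z-alkene holds the two termini syn, and the cyclohexene closes through the peripheral bond C6–C7; only the proximal diene can react, because the distal dienes would need a trans-alkene inside the tether ring. C7 and C7a follow from suprafacial addition to the (E)-enal, C6 from the E geometry of the C5=C6 alkene (side chain outside, methyl inside), and the trans ring fusion from the endo-CHO/exo-tether transition state that terminally activated nonatrienes prefer, in which the C3a–C7a bond leads. The π-face is set by C3: A(1,3) strain with the C4 methyl holds C3–H in the diene plane, so the tether reaches C3a anti to the C3 methyl, which puts C3-Me cis to C3a-H as in the target. The step needs endo over exo selectivity and this facial selectivity; the C7-Me/C1-Et A(1,3) strain already twists the dienal out of planarity, so the perpendicular geometry needed for closure costs little conjugation. The moderate temperature should keep the [1,5]-hydrogen shift of the Z-dienal slow.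

Step 12
Reactants: 15 (1R,3aR,4R,5S,7aS)-3-ethyl-1,4,5,7-tetramethyl-5-[(1E,3E)-2-methyl-4-phenylbuta-1,3-dien-1-yl]-3a,4,5,7a-tetrahydro-1H-indene-4-carbaldehyde
Product: 16 zyggomphic acid B, (1R,3aR,4R,5S,7aS)-3-ethyl-1,4,5,7-tetramethyl-5-[(1E,3E)-2-methyl-4-phenylbuta-1,3-dien-1-yl]-3a,4,5,7a-tetrahydro-1H-indene-4-carboxylic acid
Conditions: NaClO2, NaH2PO4, 2-methyl-2-butene (excess), t-BuOH/THF/H2O, 0 °C to rt
Reagents that add atoms: sodium chlorite, [Na+].[O-]Cl=O
Why: Pinnick oxidation converts the hindered, non-enolisable aldehyde on the quaternary carbon to the acid, and the alkene scavenger removes HOCl so the ring alkenes and the styryl diene should survive.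

## Compound list

1 | methyl (S)-3-hydroxy-2-methylpropanoate | COC(=O)[C@@H](C)CO | starting material
2 | methyl (S)-3-[(tert-butyldimethylsilyl)oxy]-2-methylpropanoate | COC(=O)[C@@H](C)CO[Si](C)(C)C(C)(C)C | intermediate
3 | (S)-3-[(tert-butyldimethylsilyl)oxy]-2-methylpropanal | O=C[C@@H](C)CO[Si](C)(C)C(C)(C)C | intermediate
4 | tert-butyl{[(2R,3Z)-4-iodo-2-methylhex-3-en-1-yl]oxy}dimethylsilane | CC/C(I)=C/[C@@H](C)CO[Si](C)(C)C(C)(C)C | intermediate
5 | (2R,3Z)-4-iodo-2-methylhex-3-en-1-ol | CC/C(I)=C/[C@@H](C)CO | intermediate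
6 | (2R,3Z)-4-iodo-2-methylhex-3-enal | CC/C(I)=C/[C@@H](C)C=O | intermediate
7 | (2E,4S,5Z)-6-iodo-2,4-dimethylocta-2,5-dienal | CC/C(I)=C/[C@@H](C)/C=C(C)/C=O | intermediate
8 | (2E,4E,6S,7Z)-8-iodo-2,4,6-trimethyldeca-2,4,7-trienal | CC/C(I)=C/[C@@H](C)/C=C(C)/C=C(C)/C=O | intermediate
9 | (2E,4E,6E,8S,9Z)-10-iodo-2,4,6,8-tetramethyldodeca-2,4,6,9-tetraenal | CC/C(I)=C/[C@@H](C)/C=C(C)/C=C(C)/C=C(C)/C=O | intermediate
10 | [(1E,3E,5E,7E,9S,10Z)-11-iodo-3,5,7,9-tetramethyltrideca-1,3,5,7,10-pentaen-1-yl]benzene | CC/C(I)=C/[C@@H](C)/C=C(C)/C=C(C)/C=C(C)/C=C/c1ccccc1 | intermediate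
11 | prop-2-yn-1-ol | C#CCO | starting material
12 | (E)-[3-(dimethylalumanyloxy)-2-methylprop-1-en-1-yl]dimethylalumane | C[Al](C)/C=C(\C)CO[Al](C)C | intermediate
13 | (2E,4Z,6S,7E,9E,11E,13E)-4-ethyl-2,6,8,10,12-pentamethyl-14-phenyltetradeca-2,4,7,9,11,13-hexaen-1-ol | CC/C(/C=C(\C)CO)=C/[C@@H](C)/C=C(C)/C=C(C)/C=C(C)/C=C/c1ccccc1 | intermediate
14 | (2E,4Z,6S,7E,9E,11E,13E)-4-ethyl-2,6,8,10,12-pentamethyl-14-phenyltetradeca-2,4,7,9,11,13-hexaenal | CC/C(/C=C(\C)C=O)=C/[C@@H](C)/C=C(C)/C=C(C)/C=C(C)/C=C/c1ccccc1 | intermediate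
15 | (1R,3aR,4R,5S,7aS)-3-ethyl-1,4,5,7-tetramethyl-5-[(1E,3E)-2-methyl-4-phenylbuta-1,3-dien-1-yl]-3a,4,5,7a-tetrahydro-1H-indene-4-carbaldehyde | CCC1=C[C@@H](C)[C@@H]2C(C)=C[C@](C)(/C=C(C)/C=C/c3ccccc3)[C@](C)(C=O)[C@@H]12 | intermediate
16 | zyggomphic acid B | CCC1=C[C@@H](C)[C@@H]2C(C)=C[C@](C)(/C=C(C)/C=C/c3ccccc3)[C@](C)(C(=O)O)[C@@H]12 | target

## Step count and risks

Total step count: 12. Longest linear sequence: 12 steps (1 to 16).

**Step 11 (key step).** The cycloaddition may pass partly through the exo (cis-fused) transition state. The skipped Z-dienal may also undergo a [1,5]-hydrogen shift from C3–H, or the inside methyl on C6 may slow the closure so far that the temperature needed erodes selectivity. The fallback sets out from 13 and returns at 16. It moves ring formation to an isolable ester, where a Lewis acid can drive the closure far below the temperature of sigmatropic shifts and enforce the endo-carbonyl mode, and it changes the endgame from aldehyde oxidation to ester cleavage. Compound 13 would be oxidised with MnO2 at 0 °C and the cold filtrate of 14 taken directly into a Pinnick oxidation to (2E,4Z,6S,7E,9E,11E,13E)-4-ethyl-2,6,8,10,12-pentamethyl-14-phenyltetradeca-2,4,7,9,11,13-hexaenoic acid F1. Alkylation with allyl bromide and K2CO3 in DMF would give the allyl ester of this acid F2. Treatment with Me2AlCl in CH2Cl2 at −78 to −30 °C (Lewis-acid-promoted intramolecular Diels–Alder reaction of a trienoate) should give the allyl ester of zyggomphic acid B F3. Pd(PPh3)4/morpholine deallylation, which does not depend on access to the hindered carbonyl, then gives 16.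

**Step 6.** Aldehyde 6 may lose configuration at its α-carbon by enolisation, or its β,γ-alkene may move into conjugation, during the slow Wittig reaction. The fallback sets out from 5 and returns at 7. It avoids any α-stereogenic aldehyde by making that carbon the nucleophile. Mitsunobu reaction of 5 with 1-phenyl-1H-tetrazole-5-thiol (PPh3, DIAD) would give 5-{[(2R,3Z)-4-iodo-2-methylhex-3-en-1-yl]sulfanyl}-1-phenyl-1H-tetrazole F4. Oxidation with ammonium molybdate/H2O2 would give 5-{[(2R,3Z)-4-iodo-2-methylhex-3-en-1-yl]sulfonyl}-1-phenyl-1H-tetrazole F5. Julia–Kocienski olefination with 1,1-dimethoxypropan-2-one (KHMDS, THF, −78 °C) would give (4S,5Z)-6-iodo-1,1-dimethoxy-2,4-dimethylocta-2,5-diene F6 as a 2E/2Z mixture. Aqueous acid hydrolysis with equilibration of the 2-methylenal to the E isomer then gives 7.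

**Step 10.** Transmetalation of the oxygen-bearing alkenylalane to the hindered α-ethyl alkenylpalladium iodide may be sluggish, or the excess Me3Al/Zr may attack or isomerise the tetraene. The fallback sets out from 10 and returns at 13. It forms the C7=C7a alkene by olefination instead of the C1–C7a bond by coupling. Pd-catalysed reductive carbonylation of 10 (CO 1 atm, Bu3SnH added slowly, Pd(PPh3)4, THF, 50 °C) would give (2Z,4S,5E,7E,9E,11E)-2-ethyl-4,6,8,10-tetramethyl-12-phenyldodeca-2,5,7,9,11-pentaenal F7. Wittig reaction with ethyl 2-(triphenylphosphoranylidene)propanoate in CH2Cl2 at rt would give ethyl (2E,4Z,6S,7E,9E,11E,13E)-4-ethyl-2,6,8,10,12-pentamethyl-14-phenyltetradeca-2,4,7,9,11,13-hexaenoate F8. DIBAL-H reduction at −78 °C then gives 13.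

## Further compounds

F1 | step 11 | (2E,4Z,6S,7E,9E,11E,13E)-4-ethyl-2,6,8,10,12-pentamethyl-14-phenyltetradeca-2,4,7,9,11,13-hexaenoic acid | CC/C(/C=C(\C)C(=O)O)=C/[C@@H](C)/C=C(C)/C=C(C)/C=C(C)/C=C/c1ccccc1
F2 | step 11 | prop-2-en-1-yl (2E,4Z,6S,7E,9E,11E,13E)-4-ethyl-2,6,8,10,12-pentamethyl-14-phenyltetradeca-2,4,7,9,11,13-hexaenoate | CC/C(/C=C(\C)C(=O)OCC=C)=C/[C@@H](C)/C=C(C)/C=C(C)/C=C(C)/C=C/c1ccccc1
F3 | step 11 | prop-2-en-1-yl (1R,3aR,4R,5S,7aS)-3-ethyl-1,4,5,7-tetramethyl-5-[(1E,3E)-2-methyl-4-phenylbuta-1,3-dien-1-yl]-3a,4,5,7a-tetrahydro-1H-indene-4-carboxylate | CCC1=C[C@@H](C)[C@@H]2C(C)=C[C@](C)(/C=C(C)/C=C/c3ccccc3)[C@](C)(C(=O)OCC=C)[C@@H]12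
F4 | step 6 | 5-{[(2R,3Z)-4-iodo-2-methylhex-3-en-1-yl]sulfanyl}-1-phenyl-1H-tetrazole | CC/C(I)=C/[C@@H](C)CSc1nnnn1-c1ccccc1
F5 | step 6 | 5-{[(2R,3Z)-4-iodo-2-methylhex-3-en-1-yl]sulfonyl}-1-phenyl-1H-tetrazole | CC/C(I)=C/[C@@H](C)CS(=O)(=O)c1nnnn1-c1ccccc1
F6 | step 6 | (4S,5Z)-6-iodo-1,1-dimethoxy-2,4-dimethylocta-2,5-diene (2E/2Z mixture) | CC/C(I)=C/[C@@H](C)C=C(C)C(OC)OC
F7 | step 10 | (2Z,4S,5E,7E,9E,11E)-2-ethyl-4,6,8,10-tetramethyl-12-phenyldodeca-2,5,7,9,11-pentaenal | CC/C(C=O)=C/[C@@H](C)/C=C(C)/C=C(C)/C=C(C)/C=C/c1ccccc1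
F8 | step 10 | ethyl (2E,4Z,6S,7E,9E,11E,13E)-4-ethyl-2,6,8,10,12-pentamethyl-14-phenyltetradeca-2,4,7,9,11,13-hexaenoate | CC/C(/C=C(\C)C(=O)OCC)=C/[C@@H](C)/C=C(C)/C=C(C)/C=C(C)/C=C/c1ccccc1
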